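The earlier runs and the new flask stem from a simulated flask with made-up constants; scatter was added.

Each target I counted had taken one open intermediate and one second intermediate, so one partner, and that count is what I handed over with these flasks.

| setting | epsilon | theta | birch | elm | cedar | ash |
|---|---|---|---|---|---|---|
| starting material | 1.4 M | 1.4 M | 1.4 M | 1.4 M | 1.4 M | 1.4 M |
| partner | 0.50 equiv | 2 equiv | 1.00 equiv | 1.00 equiv | 1.00 equiv | 1.00 equiv |
| protic impurity | 0.14 M | 0.14 M | 0.140 M | 0.140 M | 0.140 M | 0.140 M |
| temperature | −25 °C | 5 °C | −20 °C | 30 °C | 5 °C |  |
| remark | run made earlier | run made earlier |  |  |  | at 30 °C until 15 h, from then on at −20 °C |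
| time |  |  | 20 h | 20 h | 20 h | 20 h |

| run | time / h | open intermediate / % | target / % |
|---|---|---|---|
| epsilon | 2.50 | 6.9 | 0.2 |
| epsilon | 5.00 | 11.9 | 0.3 |
| epsilon | 8.00 | 17.7 | 0.8 |
| epsilon | 10.0 | 21.2 | 1.4 |
| epsilon | 12.0 | 24.1 | 2.9 |
| epsilon | 15.0 | 28.5 | 3.6 |
| theta | 0.333 | 27.3 | 13.0 |
| theta | 0.833 | 17.4 | 43.0 |
| theta | 2.00 | 1.5 | 61.9 |
| theta | 2.50 | 0.6 | 62.0 |
| theta | 4.00 | 0 | 62.3 |

(each reading ± 0.3 percentage points)

- in percentages every species weighs as the starting material in it: one side product counts as two
- candidate steps: starting material -> open intermediate; partner -> second intermediate; open intermediate + second intermediate -> target; starting material + target -> side product; partner + protic impurity -> quenched reagent; target <-> isomer of the product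

* the flask that comes out highest in amount of open intermediate, in percent of the starting material charged, or "all alike" when all lie within 1.5 percentage points (birch / elm / cedar / ash / all alike)
* open intermediate at the end, in percent of the starting material charged, birch
* open intermediate at the end, in percent of the starting material charged, elm
* open intermediate at the end, in percent of the starting material charged, cedar
* open intermediate at the end, in percent of the starting material charged, ash

I charged partner one to one, but each protic impurity can spend a partner as quenched reagent:

c(protic impurity) / c(starting material) = 0.140 M / 1.4 M = 10.0%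

I called this the stranded share: the part of the charge that finds no partner, which makes partner the limiting reagent. Each side product takes one starting material that never opens, so for a flask in which starting material, partner, second intermediate and protic impurity have reacted to the end I wrote:

open intermediate left = stranded share − side product / 2

Theta's target stood at 61.9% after 2.00 h and 62.3% after 4.00 h, so at 5 °C it had stopped moving well before 20 h, though with excess partner. I therefore expected cedar and elm to have finished by the time you came, each holding somewhat under 10.0%. Ash has 15 h hot, far longer than theta needed, so I expected it to match elm.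

Birch was different. Epsilon at −25 °C held open intermediate and target together at 32.1% after 15.0 h, with 28.5% of that still open intermediate, so I expected birch at −20 °C to be unfinished and highest.

My note said to leave the baths alone, since my count held the stranded share of elm, cedar and ash open through further waiting or cooling.

The forecast gave birch as highest, with 35%, 0.3%, 2.5% and 0.3% for birch, elm, cedar and ash, saying “Ash matches elm, since cooling changes nothing”, and its elm figure stood below my stranded share.

Birch came out highest at 34.3%, against 8.08% for elm, 6.04% for cedar and 8.08% for ash. Ash held 8.08% at the change of temperature and 8.08% at the end, with partner at 0%. For elm, the stranded share, corrected for the 0.66% of impurity unspent and with 3.71% side product, gives: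

10.0% × (1 − 0.66%) − 3.71% / 2 = 8.08%

    starting material → open intermediate (k = 0.0556 /h, Ea = 79.0 kJ/mol)
    partner → second intermediate (k = 0.0261 /h, Ea = 81.0 kJ/mol)
    open intermediate + second intermediate → target (k = 0.611 /M/h, Ea = 57.0 kJ/mol)
    starting material + target → side product (k = 0.0252 /M/h, Ea = 60.0 kJ/mol)
    partner + protic impurity → quenched reagent (k = 0.266 /M/h, Ea = 69.0 kJ/mol)
    target ⇌ isomer of the product (K = 0.785, k = 0.0207 /h, Ea = 93.0 kJ/mol, ΔH = −15.0 kJ/mol)
    (constants at −20 °C)

A flask like birch but kept at −5 °C has the same stranded share, 10.0%, but with 0.991% of partner and 0.0196 M of second intermediate still unused and 10.8% side product, so the count gives 6.98%. The computed flask gives 6.97%.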